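**Plan**

Numbering: the cyclohexene ring is C1 (OMe), C2 (=CH), C3 (=C, carries C7H2OBz), C4 (OH), C5 (OBz), C6 (OH). The target is 1S,4R,5R,6R, with O1, O4 and O5 on one face and O6 on the other.
Retrosynthesis: the acyl–oxygen bonds at O5 and O7 are cut first and C7 is raised to a methyl ester. The ring bond C3–C4 is cut next, then C2=C3, which leads to a 2-O-methyl-D-xylose unit and a two-carbon ylide.
Enabling feature: inside the ring, C3 is the α-carbon of the acrylate unit C2=C3–C7 and is bonded to carbinol C4. This α-(hydroxyalkyl)acrylate is the product pattern of a Morita–Baylis–Hillman reaction, so the carbocycle opens to an acyclic enoate aldehyde.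
Forward: D-xylose is oxidised to its 1,4-lactone and O2 is methylated. A Wittig reaction extends sugar C1 (C2=C3 and C7) and sugar C5 becomes the aldehyde. The only carbocycle closes in step 8, and reduction plus two ordered benzoylations finish the molecule.
Stereochemistry: C1, C6 and C5 are C2, C3 and C4 of D-xylose and no bond to them is broken. C4 is created in the ring closure under substrate control.

Key step: step 8

Remark: the lactol of step 4 is used as its anomeric mixture, because that centre disappears in step 5. From step 5 on, atoms are addressed by the target numbering given above.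

**Step 1**
Reactants: 1 D-xylose
Product: 3 D-xylono-1,4-lactone, via D-xylonic acid 2 (not isolated)
Conditions: Br2, K2CO3, H2O, 0 °C to rt; then evaporation from AcOH, 50 °C
Reagents that add atoms: water, SMILES O
Why: Bromine-water oxidation of an aldose acts only on the anomeric hemiacetal carbon, and acid 2 closes through O4 to the five-membered lactone on concentration, so the three carbinol centres are carried over unchanged.

**Step 2**
Reactants: 3 D-xylono-1,4-lactone; 4 2,2-dimethoxypropane
Product: 5 3,5-O-isopropylidene-D-xylono-1,4-lactone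
Conditions: Me2C(OMe)2 (1.5 equiv), p-TsOH·H2O (cat.), acetone, rt; Et3N
Reagents that add atoms: 2,2-dimethoxypropane 4, SMILES COC(C)(C)OC
Why: In this acid-catalysed transacetalisation O3 and the C5 hydroxymethyl arm lie on the same face of the lactone and close a cis-fused 1,3-dioxane, whereas O2 is trans to O3, cannot be bridged and stays as the only free hydroxyl.

**Step 3**
Reactants: 5 3,5-O-isopropylidene-D-xylono-1,4-lactone; 6 iodomethane
Product: 7 3,5-O-isopropylidene-2-O-methyl-D-xylono-1,4-lactone
Conditions: MeI, Ag2O, 4 Å MS, MeCN, rt, dark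
Reagents that add atoms: iodomethane 6, SMILES CI
Why: Purdie methylation alkylates the free hydroxyl under essentially non-basic conditions, so neither epimerisation at the lactone α-carbon nor β-elimination of O3 should intervene.

**Step 4**
Reactants: 7 3,5-O-isopropylidene-2-O-methyl-D-xylono-1,4-lactone
Product: 8 3,5-O-isopropylidene-2-O-methyl-D-xylofuranose (anomeric mixture)
Conditions: i-Bu2AlH (1.1 equiv), CH2Cl2, −78 °C; aq. potassium sodium tartrate
Reagents that add atoms: none
Why: Partial reduction of a γ-lactone with one equivalent of i-Bu2AlH stops at the lactol because the tetrahedral aluminium hemiacetal is stable at −78 °C, and the new anomeric centre is of no consequence.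

**Step 5**
Reactants: 8 3,5-O-isopropylidene-2-O-methyl-D-xylofuranose; 9 methyl (triphenylphosphoranylidene)acetate
Product: 11 methyl (2E,4S)-4-[(4S,5R)-5-hydroxy-2,2-dimethyl-1,3-dioxan-4-yl]-4-methoxybut-2-enoate, via open-chain hydroxy aldehyde 10 (not isolated)
Conditions: Ph3P=CHCO2Me (1.5 equiv), PhCO2H (cat.), toluene, 70 °C
Reagents that add atoms: methyl (triphenylphosphoranylidene)acetate 9, SMILES COC(=O)C=P(c1ccccc1)(c1ccccc1)c1ccccc1
Why: Wittig olefination of a lactol through its open form 10 with a stabilised ylide should give mainly the (E)-enoate (a geometry erased again in step 8), builds C2=C3 together with C7 and frees the former ring oxygen as the C5 hydroxyl, which has no strong base present to drive it back onto the enoate.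

**Step 6**
Reactants: 11 methyl (2E,4S)-4-[(4S,5R)-5-hydroxy-2,2-dimethyl-1,3-dioxan-4-yl]-4-methoxybut-2-enoate
Product: 12 methyl (2E,4S)-4-[(4R,5R)-5-(hydroxymethyl)-2,2-dimethyl-1,3-dioxolan-4-yl]-4-methoxybut-2-enoate
Conditions: CSA (5 mol %), dry acetone, rt; Et3N
Reagents that add atoms: none
Why: In this acid-catalysed acetal migration under thermodynamic control the 2,2-dimethyl-1,3-dioxane, with its unavoidable axial methyl group, gives way to the trans-4,5-disubstituted dioxolane on the threo C5/C6 diol (the ring type also preferred when xylitol is acetonated), and the primary C4 hydroxyl is released.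

**Step 7**
Reactants: 12 methyl (2E,4S)-4-[(4R,5R)-5-(hydroxymethyl)-2,2-dimethyl-1,3-dioxolan-4-yl]-4-methoxybut-2-enoate
Product: 13 methyl (2E,4S)-4-[(4R,5S)-5-formyl-2,2-dimethyl-1,3-dioxolan-4-yl]-4-methoxybut-2-enoate
Conditions: TEMPO (10 mol %), PhI(OAc)2 (1.1 equiv), CH2Cl2, rt
Reagents that add atoms: none
Why: Oxoammonium (TEMPO) oxidation of a primary alcohol stops at the aldehyde in dry CH2Cl2 and is non-basic, so the enoate, the acetonide and the α-centre C5 are left alone.

**Step 8**
Reactants: 13 methyl (2E,4S)-4-[(4R,5S)-5-formyl-2,2-dimethyl-1,3-dioxolan-4-yl]-4-methoxybut-2-enoate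
Product: 16 methyl (1S,4R,5R,6R)-4-hydroxy-1-methoxy-5,6-(isopropylidenedioxy)cyclohex-2-ene-3-carboxylate, via phosphonium enolate 14 (not isolated), via phosphonium aldolate 15 (not isolated)
Conditions: PMe3 (0.3 equiv, 1 M in THF), CH2Cl2/t-BuOH 9:1, 0.02 M, rt, Ar
Reagents that add atoms: none
Why: PMe3 adds reversibly to C2 to give enolate 14, whose α-carbon C3 attacks the C4 aldehyde to give aldolate 15, after which proton transfer from C3 to oxygen (relayed by t-BuOH) and E1cB loss of PMe3 restore C2=C3 and free the catalyst. This is an intramolecular Morita–Baylis–Hillman reaction, the type known for 7-oxohept-2-enoates, which close to 6-hydroxycyclohex-1-enecarboxylates under trialkylphosphine catalysis. The cyclohexene closes in the 6-(enolexo)-exo-trig mode, since both the enolate bond C3=C7 and the C4=O bond lie outside the forming ring. The one new stereocentre, C4, is under substrate control: in the chair-like transition state the trans-dioxolane holds O5 and O6 equatorial and the C1 methoxy group is equatorial too, the forming C3–C4 bond is antiperiplanar to C5–O (polar Felkin–Anh alignment), and an equatorial C4–O would eclipse the exocyclic ester enolate (A(1,3) strain), so the oxygen should take the axial site, cis to O5 (4R), which is also the isomer favoured at equilibrium because a pseudoaxial hydroxyl avoids A(1,2) strain with the ester. The step needs closure to win over intermolecular coupling, aldehyde enolisation and loss of methoxide from C1, which is served by high dilution, by the chain pre-folded on the trans-dioxolane and by the inductively activated α,β-dialkoxy aldehyde, while C5 cannot drift because the trans-4,5-disubstituted dioxolane is already the more stable epimer. The transient centres at C2 and C3 vanish with the phosphine, so the alkene geometry of 13 does not matter.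

**Step 9**
Reactants: 16 methyl (1S,4R,5R,6R)-4-hydroxy-1-methoxy-5,6-(isopropylidenedioxy)cyclohex-2-ene-3-carboxylate
Product: 17 (1S,4R,5R,6R)-3-(hydroxymethyl)-1-methoxy-5,6-(isopropylidenedioxy)cyclohex-2-en-4-ol
Conditions: i-Bu2AlH (3.5 equiv), CH2Cl2, −78 to −40 °C; aq. potassium sodium tartrate
Reagents that add atoms: none
Why: 1,2-Reduction of an α,β-unsaturated ester by i-Bu2AlH gives the allylic alcohol without conjugate reduction, the first equivalent being consumed by the C4 hydroxyl, and the acetonide and methyl ether are inert at low temperature.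

**Step 10**
Reactants: 17 (1S,4R,5R,6R)-3-(hydroxymethyl)-1-methoxy-5,6-(isopropylidenedioxy)cyclohex-2-en-4-ol; 18 benzoyl chloride
Product: 19 [(1S,4R,5R,6R)-4-hydroxy-1-methoxy-5,6-(isopropylidenedioxy)cyclohex-2-en-3-yl]methyl benzoate
Conditions: BzCl (1.05 equiv), pyridine, CH2Cl2, −40 to 0 °C
Reagents that add atoms: benzoyl chloride 18, SMILES O=C(Cl)c1ccccc1
Why: In this selective acylation of a primary over a secondary alcohol the C7 hydroxyl is unhindered, whereas the C4 hydroxyl is pseudoaxial and flanked by C3 and the dioxolane, so one equivalent of BzCl at low temperature should stop at the monoester.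

**Step 11**
Reactants: 19 [(1S,4R,5R,6R)-4-hydroxy-1-methoxy-5,6-(isopropylidenedioxy)cyclohex-2-en-3-yl]methyl benzoate
Product: 20 [(1S,4R,5R,6S)-4,5,6-trihydroxy-1-methoxycyclohex-2-en-3-yl]methyl benzoate (same geometry as 19; the C6 descriptor changes only through priorities)
Conditions: AcOH/H2O 4:1, 40 °C
Reagents that add atoms: none
Why: Acid hydrolysis cleaves the strained trans-fused dioxolane under conditions mild enough to spare the allylic benzoate and the allylic methyl ether and to avoid acyl migration.

**Step 12**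
Reactants: 20 [(1S,4R,5R,6S)-4,5,6-trihydroxy-1-methoxycyclohex-2-en-3-yl]methyl benzoate; 18 benzoyl chloride
Product: 21 (1S,4R,5R,6R)-5-benzoyloxy-3-(benzoyloxymethyl)-4,6-dihydroxy-1-methoxycyclohex-2-ene (CNP0349013.6)
Conditions: BzCl (1.1 equiv), Ph2BOCH2CH2NH2 (10 mol %), i-Pr2NEt (1.5 equiv), MeCN, rt
Reagents that add atoms: benzoyl chloride 18, SMILES O=C(Cl)c1ccccc1
Why: In this borinic-acid-catalysed regioselective acylation of a cis-1,2-diol the catalyst binds reversibly the only cis-diol (C4/C5) and activates its equatorial oxygen O5, as in the O3-selective acylation of galacto-configured pyranoside triols whose equatorial, equatorial, axial array matches C6, C5, C4 here, while pseudoaxial O4 and unbound O6 stay free.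

**Compound list**

1 | D-xylose | O=C[C@H](O)[C@@H](O)[C@H](O)CO | starting material
2 | D-xylonic acid | OC(=O)[C@H](O)[C@@H](O)[C@H](O)CO | intermediate
3 | D-xylono-1,4-lactone | O=C1[C@H](O)[C@@H](O)[C@@H](CO)O1 | intermediate
4 | 2,2-dimethoxypropane | COC(C)(C)OC | starting material
5 | 3,5-O-isopropylidene-D-xylono-1,4-lactone | O=C1[C@H](O)[C@H]2OC(C)(C)OC[C@H]2O1 | intermediate
6 | iodomethane | CI | starting material
7 | 3,5-O-isopropylidene-2-O-methyl-D-xylono-1,4-lactone | O=C1[C@H](OC)[C@H]2OC(C)(C)OC[C@H]2O1 | intermediate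
8 | 3,5-O-isopropylidene-2-O-methyl-D-xylofuranose (anomeric mixture) | OC1[C@H](OC)[C@H]2OC(C)(C)OC[C@H]2O1 | intermediate
9 | methyl (triphenylphosphoranylidene)acetate | COC(=O)C=P(c1ccccc1)(c1ccccc1)c1ccccc1 | starting material
10 | 3,5-O-isopropylidene-2-O-methyl-aldehydo-D-xylose (open-chain hydroxy aldehyde) | O=C[C@H](OC)[C@H]1OC(C)(C)OC[C@H]1O | intermediate
11 | methyl (2E,4S)-4-[(4S,5R)-5-hydroxy-2,2-dimethyl-1,3-dioxan-4-yl]-4-methoxybut-2-enoate | COC(=O)/C=C/[C@H](OC)[C@H]1OC(C)(C)OC[C@H]1O | intermediate
12 | methyl (2E,4S)-4-[(4R,5R)-5-(hydroxymethyl)-2,2-dimethyl-1,3-dioxolan-4-yl]-4-methoxybut-2-enoate | CO[C@@H](/C=C/C(=O)OC)[C@H]1OC(C)(C)O[C@@H]1CO | intermediate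
13 | methyl (2E,4S)-4-[(4R,5S)-5-formyl-2,2-dimethyl-1,3-dioxolan-4-yl]-4-methoxybut-2-enoate | CO[C@@H](/C=C/C(=O)OC)[C@H]1OC(C)(C)O[C@@H]1C=O | intermediate
14 | phosphonium enolate (PMe3 on C2, ester enolate C3=C7) | CO[C@@H](C([P+](C)(C)C)C=C([O-])OC)[C@H]1OC(C)(C)O[C@@H]1C=O | intermediate
15 | phosphonium aldolate (ring closed, C4 alkoxide) | CO[C@H]1C([P+](C)(C)C)C(C(=O)OC)[C@@H]([O-])[C@H]2OC(C)(C)O[C@H]12 | intermediate
16 | methyl (1S,4R,5R,6R)-4-hydroxy-1-methoxy-5,6-(isopropylidenedioxy)cyclohex-2-ene-3-carboxylate | CO[C@H]1C=C(C(=O)OC)[C@@H](O)[C@H]2OC(C)(C)O[C@H]12 | intermediate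
17 | (1S,4R,5R,6R)-3-(hydroxymethyl)-1-methoxy-5,6-(isopropylidenedioxy)cyclohex-2-en-4-ol | CO[C@H]1C=C(CO)[C@@H](O)[C@H]2OC(C)(C)O[C@H]12 | intermediate
18 | benzoyl chloride | O=C(Cl)c1ccccc1 | starting material
19 | [(1S,4R,5R,6R)-4-hydroxy-1-methoxy-5,6-(isopropylidenedioxy)cyclohex-2-en-3-yl]methyl benzoate | CO[C@H]1C=C(COC(=O)c3ccccc3)[C@@H](O)[C@H]2OC(C)(C)O[C@H]12 | intermediate
20 | [(1S,4R,5R,6S)-4,5,6-trihydroxy-1-methoxycyclohex-2-en-3-yl]methyl benzoate | CO[C@H]1C=C(COC(=O)c2ccccc2)[C@@H](O)[C@@H](O)[C@@H]1O | intermediate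
21 | (1S,4R,5R,6R)-5-benzoyloxy-3-(benzoyloxymethyl)-4,6-dihydroxy-1-methoxycyclohex-2-ene | CO[C@H]1C=C(COC(=O)c2ccccc2)[C@@H](O)[C@@H](OC(=O)c2ccccc2)[C@@H]1O | target

Total step count: 12. Longest linear sequence: 12 steps (1 to 21).

**Steps most likely to fail**

First, step 8.
- The reversible aldol addition may stall before the slow proton transfer.
- The phosphonium enolate may be diverted by ylide formation and loss of methoxide from C1.
- The strain of the trans-fused bicycle may push the equilibrium back to the open chain.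
- Facial selectivity at C4 may be lower than the transition-state analysis suggests.

The fallback sets out from 13 and returns at 16. It replaces the catalytic phosphine by a stoichiometric sulfur nucleophile that is removed in a separate oxidative operation, so that ring closure no longer depends on the proton-transfer and elimination steps. PhSLi (THF, −40 °C, cold AcOH quench) adds to C2, and the lithium enolate closes onto the aldehyde in a thiolate-triggered Michael–aldol tandem cyclisation. This gives methyl 4-hydroxy-1-methoxy-5,6-(isopropylidenedioxy)-2-(phenylsulfanyl)cyclohexane-3-carboxylate F1. Oxidation with mCPBA (1 equiv, CH2Cl2, −78 °C) gives methyl 4-hydroxy-1-methoxy-5,6-(isopropylidenedioxy)-2-(phenylsulfinyl)cyclohexane-3-carboxylate F2. Warming F2 in toluene over CaCO3 (80 °C) eliminates the sulfoxide towards the acidic C3–H and delivers 16.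

Second, step 12. The catalyst may discriminate incompletely between O5 and O6, and the benzoyl group may migrate around the triol under the amine base.

The fallback sets out from 20 and returns at 21. It blocks O6 before the second benzoate is introduced, so that only the cis-diol remains to be differentiated.
- Me2C(OMe)2 and PPTS in acetone at rt should give the cis-fused, thermodynamically preferred 4,5-O-isopropylidene 7-benzoate F3, with only the C6 hydroxyl free.
- TBSOTf and 2,6-lutidine convert it into the 6-O-TBS 4,5-O-isopropylidene 7-benzoate F4.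
- TFA/H2O/CH2Cl2 at 0 °C removes the acetonide to give the 6-O-TBS 4,5-diol 7-benzoate F5.
- Bu2SnO (toluene, reflux, water removal) followed by BzCl at 0 °C acylates the equatorial oxygen of the single stannylene acetal to give the 6-O-TBS 5,7-dibenzoate F6.
- HF·pyridine in THF at 0 °C then frees O6 and gives 21.

Third, step 6. The equilibration may stop at a mixture of the internal and the terminal dioxolane, and adventitious water may cause partial loss of the acetal.

The fallback sets out from 11 and returns at 12. It fixes the position of the acetonide by blocking the primary hydroxyl.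
- AcOH/H2O at rt gives methyl (E)-2,3-dideoxy-4-O-methyl-D-xylo-hept-2-enonate F7.
- TBDPSCl and imidazole (CH2Cl2, 0 °C) silylate only the primary hydroxyl to give methyl (E)-7-O-(tert-butyldiphenylsilyl)-2,3-dideoxy-4-O-methyl-D-xylo-hept-2-enonate F8.
- Me2C(OMe)2 and PPTS (CH2Cl2, rt) can then bridge only the remaining threo-diol, giving methyl (E)-7-O-(tert-butyldiphenylsilyl)-2,3-dideoxy-5,6-O-isopropylidene-4-O-methyl-D-xylo-hept-2-enonate F9.
- Bu4NF buffered with AcOH (THF, 0 °C) releases 12 without alkoxide addition to the enoate.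

**Further compounds**

F1 | step 8 | methyl 4-hydroxy-1-methoxy-5,6-(isopropylidenedioxy)-2-(phenylsulfanyl)cyclohexane-3-carboxylate (C1, C4, C5, C6 as in 16; C2/C3 mixture) | CO[C@H]1C(Sc3ccccc3)C(C(=O)OC)[C@@H](O)[C@H]2OC(C)(C)O[C@H]12
F2 | step 8 | methyl 4-hydroxy-1-methoxy-5,6-(isopropylidenedioxy)-2-(phenylsulfinyl)cyclohexane-3-carboxylate (C1, C4, C5, C6 as in 16; C2/C3/S mixture) | CO[C@H]1C(S(=O)c3ccccc3)C(C(=O)OC)[C@@H](O)[C@H]2OC(C)(C)O[C@H]12
F3 | step 12 | 4,5-O-isopropylidene 7-benzoate (cis-fused acetonide on O4/O5 of 20, C6 hydroxyl free) | CO[C@H]1C=C(COC(=O)c3ccccc3)[C@H]2OC(C)(C)O[C@H]2[C@@H]1O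
F4 | step 12 | 6-O-TBS 4,5-O-isopropylidene 7-benzoate | CO[C@H]1C=C(COC(=O)c3ccccc3)[C@H]2OC(C)(C)O[C@H]2[C@@H]1O[Si](C)(C)C(C)(C)C
F5 | step 12 | 6-O-TBS 4,5-diol 7-benzoate | CO[C@H]1C=C(COC(=O)c2ccccc2)[C@@H](O)[C@@H](O)[C@@H]1O[Si](C)(C)C(C)(C)C
F6 | step 12 | 6-O-TBS 5,7-dibenzoate | CO[C@H]1C=C(COC(=O)c2ccccc2)[C@@H](O)[C@@H](OC(=O)c2ccccc2)[C@@H]1O[Si](C)(C)C(C)(C)C
F7 | step 6 | methyl (E)-2,3-dideoxy-4-O-methyl-D-xylo-hept-2-enonate | COC(=O)/C=C/[C@H](OC)[C@@H](O)[C@H](O)CO
F8 | step 6 | methyl (E)-7-O-(tert-butyldiphenylsilyl)-2,3-dideoxy-4-O-methyl-D-xylo-hept-2-enonate | COC(=O)/C=C/[C@H](OC)[C@@H](O)[C@H](O)CO[Si](c1ccccc1)(c1ccccc1)C(C)(C)C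
F9 | step 6 | methyl (E)-7-O-(tert-butyldiphenylsilyl)-2,3-dideoxy-5,6-O-isopropylidene-4-O-methyl-D-xylo-hept-2-enonate | CO[C@@H](/C=C/C(=O)OC)[C@H]1OC(C)(C)O[C@@H]1CO[Si](c1ccccc1)(c1ccccc1)C(C)(C)C
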